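Remark on the chemistry: ring B is taken from commercial 3,4,5-trihydroxybenzaldehyde (sold as its monohydrate) instead of a gallic ester, which saves a reduction–oxidation pair. Flavone locants (O1, C2 … C8a; rings A, B, C) are used for every intermediate, open-chain ones included.

## Structural features

The target is a flavone: benzene ring A is fused through C4a–C8a to the 4-pyranone ring C (O1, C2, C3, C4), and the 3,4,5-trihydroxyphenyl ring B is attached to C2 by one C–C bond. It has no stereocentre, so the problem is purely one of constitution: of seven substituent oxygens only those on C3 and C7 are methylated, and the other five are free phenols. Ring A is oxygenated at C5, C7, C8 and C8a; the hydroxyls on C5 and C8 are para to each other, a hydroquinone that air and base convert into the 5,8-quinone, and ring B is a pyrogallol of similar sensitivity. If ring C is opened by hot acid or base it can reclose through the C5 oxygen (Wessely–Moser rearrangement) to the 5,6,7-oxygenated isomer, so the unprotected nucleus should meet neither. The real difficulty is regiochemical: which of the four ring A oxygens becomes O1, how C7 remains the only ring A methyl ether, and how an oxygen is brought to C3, which has no handle in a finished flavone. The key step exploits the C2≡C3 triple bond of an aryl alkynyl ketone together with the methoxyl on C8a: the ether oxygen becomes O1 by bonding to C2 while C3 takes up iodine. The C8a and C7 methoxyls stem from the two equivalent methoxyls of the mirror-symmetric hydroquinone 3, whose hydroxyls become O5 and O8, so ring A never needs a regioselective oxygenation.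

## Logic of the disconnections

**15 from 14.** The last bonds cut are the three O–CH2 bonds of the ring B ethers. 15 combines a pyrogallol with a hydroquinone and is the most easily oxidised compound of the sequence, so it should appear only in the final step and under neutral, reducing conditions. The cut gains nothing in skeleton but confines the sensitivity to one operation. The forward step must remove benzyl groups without touching the C2=C3 bond or the two methyl ethers, and 14 must arrive with ring A already free, because no further deprotection can follow.

**14 from 12.** Next the C3–O bond of the C3 methoxyl is cut, and O5 and O8 are returned to their acylated form. C3 of a flavone has no selective reactivity towards oxygen electrophiles beside two electron-rich arenes, whereas a C3–I bond is a unique site for exchange against methoxide at CuI–1,10-phenanthroline. The same methoxide removes both ring A esters (through 13), so C–O formation and deprotection share one step. The demand is that the coupling at C3 outruns reductive loss of iodine and attack of methoxide on C2, and that the bis-phenoxide is kept from oxygen.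

**12 from 11 (key cut).** O1–C2 and C3–I are removed together and ring C is opened. Both bonds can be made in one anti addition across C2≡C3, with the ether oxygen on C8a as nucleophile and an iodonium ion as electrophile. The oxygen that becomes O1 can therefore stay methylated up to this point, and no ring A phenol has to be singled out. The gain is one ring and the only heteroatom handle that is not already in the starting materials. The forward step must be selective in three ways: attack by the C8a oxygen and not the C5 oxygen, 6-endo and not 5-exo closure, and activation of the alkyne in preference to iodination of the arenes. The first is the reason why O5 and O8 are esters and not ethers. The atom mapping between 11 and 12 is: the ring carbon of 11 that bears the acyl group is C4a, its methoxylated neighbour is C8a and its acyloxylated neighbour is C5.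

**11 from 6 and 9 (through 10).** 11 is cut at C4–C3, between the carbonyl carbon and the alkyne. This is the most convergent cut, giving a ring A acid and a ring B alkyne of similar size, and it is made at the acid chloride level. The cut at the aldehyde level (metal acetylide of 9 added to 5, then oxidation) costs the same number of steps but is the weaker design. It creates an alkoxide on the carbon attached to C4a, from which O-to-O transfer of the C5 acyl group through a six-membered transition state is expected, and it exposes two aryl esters to a strongly basic nucleophile. Acylation of the terminal alkyne under PdCl2(PPh3)2 and CuI forms the ketone directly, with a tertiary amine as the only base. It requires that a di-ortho-substituted aroyl chloride still undergoes oxidative addition.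

**6 from 5 from 4.** The C4a–C4 bond is cut next. 4 has a mirror plane through its two acyloxylated carbons, so its two ring hydrogens are identical, each ortho to one methoxyl and para to the other; electrophilic formylation can give only 5, and oxidation adjusts the level to 6. The symmetry argument has a limit: the two methoxyls are equivalent only up to 4. From 5 onwards one is ortho to the new carbon (the future O1 donor) and the other para (the future C7 methoxyl), so the choice is made by this substitution and not during ring closure. The formylation must leave the ortho methyl ether, which now chelates, and both esters intact.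

**4 from 1 and 2.** 4 is cut at its two O–acyl bonds and taken back by two electrons to 1, the cheap, air-stable form of the symmetric core; two equivalents of 2 supply the acyl groups. A hindered acyl group is wanted because it has to survive TiCl4, chlorite, a tertiary amine and an iodonium source, make O5 non-nucleophilic in the key step, and still leave with methoxide. The forward step has to acylate the air-sensitive 3 without isolating it, including the hydroxyl between the two methoxyls.

**9 from 8 from 7.** 9 is cut between its two alkyne carbons, which traces C2 to the formyl carbon of 8 and C3 to a one-carbon reagent, and 8 is cut at its three O–benzyl bonds to give 7. Benzyl ethers pass every later step and leave in the final hydrogenolysis. The homologation must work on an electron-rich, non-enolisable aldehyde under mild base.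

## Other disconnections considered

Alternative 1: The cut is C3–C4.
- Forward key step: the dialdehyde 3,6-bis(benzyloxy)-4-methoxy-2-{2-oxo-1-[3,4,5-tris(benzyloxy)phenyl]ethoxy}benzaldehyde A1 would be treated with 3-benzyl-5-(2-hydroxyethyl)-4-methylthiazolium chloride and Et3N. The carbene formed from the thiazolium salt adds to the aromatic formyl group, the acyl-anion equivalent attacks the aliphatic aldehyde (crossed intramolecular benzoin reaction), and ring C closes as the 3-hydroxychroman-4-one A2, a racemic mixture of diastereomers.
- In its favour: the C3 oxygen arrives with the ring closure, the catalyst is organic, no halogen or copper is needed, and ring A stays benzylated until a single hydrogenolysis frees all five phenols.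
- Against it here: A1 contains an α-aryl-α-aryloxy acetaldehyde that should enolise, epimerise and oxidise easily. Its synthesis needs a ring A salicylaldehyde with only the C8a hydroxyl free, which the symmetric core cannot supply without a selective deprotection. A2 is one dehydrogenation short of a flavone and lacks the C3 methyl group, so its two stereocentres are made only to be destroyed.
- Comparison on structure: the alternative is the better in keeping the hydroquinone protected to the end, and the worse in access to the ring A fragment.
- Comparison on mechanism: it is the equal in regiochemical certainty (one mode of closure only) and the better in mildness, but it closes ring C at the wrong oxidation level, whereas the iodocyclisation gives the aromatic pyranone directly.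
- Comparison on step economy: it loses, because O-methylation, dehydrogenation and a longer fragment synthesis outweigh the saved methoxylation.

Alternative 2: The cuts are C4a–C4, C4–C3 and O1–C2, all in ring C.
- Forward key step: 2,5-bis(benzyloxy)-6-iodo-3-methoxyphenol A3 and the alkyne 9 would be combined under CO (1 atm) with PdCl2(PPh3)2 in Et2NH. Oxidative addition, insertion of CO and acylation of the alkyne give an o-hydroxyaryl ynone in the flask, which the amine closes 6-endo to the flavone A4.
- In its favour: it is the most convergent assembly of ring C (three bonds in one operation), it uses the same alkyne 9, and closure through a free phenol needs no dealkylation.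
- Against it here: A4 carries hydrogen at C3, so an oxygen must still be introduced there (epoxidation of the enol-ether double bond, or metalation, borylation and oxidation) and then methylated. A3 is a fully differentiated tetraoxygenated iodophenol whose preparation cannot profit from symmetry. The aryl iodide is electron rich and flanked by two substituents, which slows oxidative addition.
- Comparison on structure: the two plans are equal in their ynone logic (both finish by forming O1–C2 on a C2≡C3 unit), and the alternative is the better in convergence.
- Comparison on mechanism: nucleophilic closure leaves hydrogen at C3 where electrophilic closure leaves iodine, which is the decisive advantage of the chosen plan.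
- Comparison on step economy: the alternative saves the preparation of 6 and 10 but pays more for A3 and for the late C3 oxidation.

Alternative 3: The cut is O1–C8a.
- Forward key step: the acylquinone 2-methoxy-5-{2-methoxy-3-oxo-3-[3,4,5-tris(benzyloxy)phenyl]propanoyl}cyclohexa-2,5-diene-1,4-dione A5 would be exposed to NaOAc. The enol oxygen of the 2-methoxy-1,3-diketone adds to C8a of the quinone (6-endo oxa-Michael addition), and tautomerisation restores ring A as the hydroquinone. The product is 5,8-dihydroxy-3,7-dimethoxy-2-[3,4,5-tris(benzyloxy)phenyl]-4H-chromen-4-one A6, the same compound as 14.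
- In its favour: ring closure and the correct oxidation state of ring A come from one internal redox event, both methyl ethers are already in place, neither halogen nor copper is used, and ring A needs no protecting group. The regiochemistry is secure because C8a is the β-carbon of both the C5 carbonyl and the side-chain ketone, while C6 is deactivated by the C7 methoxyl.
- Against it here: A5 is a quinone carrying a 1,3-dicarbonyl unit with an acidic methine. It is strongly electrophilic and oxidising, open to addition of water or acetate and to redox exchange with its own product A6. It has to be generated by oxidising an acylhydroquinone in the presence of the electron-rich ring B ethers, after a separate Claisen-type assembly of the diketone.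
- Comparison on structure: the alternative is the better at the end, since its key product already is 14 and the C3 methoxyl needs no coupling.
- Comparison on mechanism: it is the equal in regiocontrol and the better in redox economy, but it depends on a far less stable precursor than the isolable 11.
- Comparison on step economy: it is at best equal, because what it saves after the key step it spends on building and oxidising the diketone.

Key step: step 7

## Route

Step 1
Reactants: 1 2,6-dimethoxy-1,4-benzoquinone; 2 pivaloyl chloride (2,2-dimethylpropanoyl chloride)
Product: 4 2,6-dimethoxy-1,4-phenylene bis(2,2-dimethylpropanoate), via 2,6-dimethoxyhydroquinone 3 (not isolated)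
Conditions: H2 (1 atm), Pd/C (10 wt%), THF, rt; filter under N2; then Et3N, DMAP (cat.), 2 (2.4 equiv in all), 0 → 40 °C
Reagents that add atoms: pivaloyl chloride (the second equivalent of 2, one acyl group per hydroxyl), CC(C)(C)C(=O)Cl
Why: Catalytic hydrogenation of a 1,4-benzoquinone to its hydroquinone is fast and clean, and acylating the air-sensitive diol 3 in solution without isolating it avoids reoxidation; DMAP-catalysed esterification (nucleophilic acyl substitution) with two equivalents of 2 should reach even the hydroxyl flanked by two methoxyls on gentle warming.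

Step 2
Reactants: 4 2,6-dimethoxy-1,4-phenylene bis(2,2-dimethylpropanoate)
Product: 5 2-formyl-3,5-dimethoxy-1,4-phenylene bis(2,2-dimethylpropanoate)
Conditions: Cl2CHOMe, TiCl4, CH2Cl2, −10 → 0 °C; then ice/1 M aq. HCl
Reagents that add atoms: dichloromethyl methyl ether, COC(Cl)Cl; water, O
Why: Rieche formylation (Friedel–Crafts-type substitution by the chloro(methoxy)carbenium ion): the two free ring positions of 4 are equivalent and each is ortho to one methoxyl and para to the other, so a single aldehyde is expected after hydrolytic work-up; a short reaction time at 0 °C is meant to spare the methyl ether that ends up ortho to the formyl group.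

Step 3
Reactants: 5 2-formyl-3,5-dimethoxy-1,4-phenylene bis(2,2-dimethylpropanoate)
Product: 6 3,6-bis[(2,2-dimethylpropanoyl)oxy]-2,4-dimethoxybenzoic acid
Conditions: NaClO2, NaH2PO4, 2-methyl-2-butene, t-BuOH/THF/H2O, rt
Reagents that add atoms: sodium chlorite, [Na+].[O-]Cl=O
Why: Pinnick oxidation converts the hindered, non-enolisable aldehyde to the acid in a weakly acidic buffer that leaves aryl pivalates alone; 2-methyl-2-butene traps HOCl so that the electron-rich ring is not chlorinated.

Step 4
Reactants: 7 3,4,5-trihydroxybenzaldehyde
Product: 8 3,4,5-tris(benzyloxy)benzaldehyde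
Conditions: BnBr (3.6 equiv), K2CO3, DMF (degassed), 60 °C
Reagents that add atoms: benzyl bromide, BrCc1ccccc1
Why: Williamson ether synthesis; the three phenoxides are alkylated by the reactive benzylic bromide while the non-enolisable aldehyde is inert, and degassing protects the pyrogallol anion from air.

Step 5
Reactants: 8 3,4,5-tris(benzyloxy)benzaldehyde
Product: 9 1,2,3-tris(benzyloxy)-5-ethynylbenzene
Conditions: dimethyl (1-diazo-2-oxopropyl)phosphonate, K2CO3, MeOH/THF, rt
Reagents that add atoms: dimethyl (1-diazo-2-oxopropyl)phosphonate, COP(=O)(OC)C(=[N+]=[N-])C(C)=O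
Why: Seyferth–Gilbert homologation in its Ohira–Bestmann form: methanolysis of the reagent releases the diazomethylphosphonate anion, whose Horner–Wadsworth–Emmons-type addition to the aldehyde, loss of N2 and 1,2-hydrogen shift of the alkylidene carbene give the terminal alkyne under conditions mild enough for benzyl ethers.

Step 6
Reactants: 6 3,6-bis[(2,2-dimethylpropanoyl)oxy]-2,4-dimethoxybenzoic acid; 9 1,2,3-tris(benzyloxy)-5-ethynylbenzene
Product: 11 3,5-dimethoxy-2-{3-[3,4,5-tris(benzyloxy)phenyl]prop-2-ynoyl}-1,4-phenylene bis(2,2-dimethylpropanoate), via aroyl chloride 10 (not isolated)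
Conditions: (COCl)2, DMF (cat.), CH2Cl2, 0 °C → rt, evaporate; then 9, PdCl2(PPh3)2 (cat.), CuI (cat.), Et3N, THF, rt, N2
Reagents that add atoms: none
Why: Acyl Sonogashira coupling: oxidative addition of the aroyl chloride 10 to zerovalent palladium, transmetallation from the copper acetylide of 9 and reductive elimination form the C4–C3 bond directly at the ketone level; no alkoxide or organolithium is generated, so the aryl pivalates can neither migrate nor be attacked, and Et3N at room temperature does not cleave them.

Step 7
Reactants: 11 3,5-dimethoxy-2-{3-[3,4,5-tris(benzyloxy)phenyl]prop-2-ynoyl}-1,4-phenylene bis(2,2-dimethylpropanoate)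
Product: 12 3-iodo-7-methoxy-4-oxo-2-[3,4,5-tris(benzyloxy)phenyl]-4H-chromene-5,8-diyl bis(2,2-dimethylpropanoate)
Conditions: ICl (1.2 equiv, 1 M in CH2Cl2), CH2Cl2, −78 °C → rt, dark; then aq. Na2S2O3
Reagents that add atoms: iodine monochloride, ClI
Why: ICl delivers an iodonium ion to C2≡C3, and the positive charge develops on C2, which is benzylic to the electron-rich ring B and β to the carbonyl. The methoxyl oxygen on C8a attacks C2 anti to iodine to give a cyclic methyloxonium ion, and chloride removes the methyl group by SN2 displacement (MeCl), which makes the closure irreversible. The closest known reaction type is the ICl-induced dealkylative cyclisation of 2-methoxyaryl alkynyl ketones to 3-iodochromones. Ring C closes in the 6-endo-dig mode; the 5-exo-dig alternative would place the cation on C3 beside the carbonyl and is disfavoured by the polarisation of the ynone. No stereocentre is formed. The step needs site selectivity between the two oxygens ortho to the acyl group: the C5 oxygen is an ester oxygen whose lone pair is engaged with the pivaloyl carbonyl, so only the ether oxygen on C8a is nucleophilic enough, and which oxygen that is was settled when the carbonyl carbon was placed on the ring in step 2. It also needs chemoselectivity for the alkyne over the arenes, which low temperature and only a slight excess of ICl should secure, since both rings are deactivated by the conjugated carbonyl and ring A also by two acyloxy groups. No Brønsted acid is produced, so the pivalates and benzyl ethers are expected to survive.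

Step 8
Reactants: 12 3-iodo-7-methoxy-4-oxo-2-[3,4,5-tris(benzyloxy)phenyl]-4H-chromene-5,8-diyl bis(2,2-dimethylpropanoate)
Product: 14 5,8-dihydroxy-3,7-dimethoxy-2-[3,4,5-tris(benzyloxy)phenyl]-4H-chromen-4-one, via 3-iodo-5,8-dihydroxyflavone 13 (not isolated)
Conditions: CuI (cat.), 1,10-phenanthroline (cat.), NaOMe (excess), MeOH (degassed), 110 °C, sealed tube, Ar; then dil. aq. HCl under Ar
Reagents that add atoms: sodium methoxide, [Na+].[O-]C
Why: Methoxide first transesterifies both aryl pivalates (giving 13 as its bis-phenoxide), then an Ullmann-type C–O coupling at monovalent copper–phenanthroline replaces the C3 iodide by methoxide; strict exclusion of air and acidification under argon keep the 5,8-hydroquinone from oxidising, and benzyl and methyl ethers are inert to methoxide.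

Step 9
Reactants: 14 5,8-dihydroxy-3,7-dimethoxy-2-[3,4,5-tris(benzyloxy)phenyl]-4H-chromen-4-one
Product: 15 5,8-dihydroxy-3,7-dimethoxy-2-(3,4,5-trihydroxyphenyl)-4H-chromen-4-one (5,8,3',4',5'-pentahydroxy-3,7-dimethoxyflavone)
Conditions: H2 (1 atm), Pd/C (10 wt%), THF/MeOH, rt; filtration and concentration under Ar
Reagents that add atoms: none
Why: Hydrogenolysis of the three aryl benzyl ethers on Pd/C under neutral conditions; the tetrasubstituted C2=C3 bond, part of a vinylogous ester, and the methyl ethers should not be affected, and work-up under argon protects the pyrogallol and hydroquinone units of 15.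

## Compound list

1 | 2,6-dimethoxy-1,4-benzoquinone | COC1=CC(=O)C=C(OC)C1=O | starting material
2 | pivaloyl chloride | CC(C)(C)C(=O)Cl | starting material
3 | 2,6-dimethoxybenzene-1,4-diol (2,6-dimethoxyhydroquinone; not isolated) | COc1cc(O)cc(OC)c1O | intermediate
4 | 2,6-dimethoxy-1,4-phenylene bis(2,2-dimethylpropanoate) | COc1cc(OC(=O)C(C)(C)C)cc(OC)c1OC(=O)C(C)(C)C | intermediate
5 | 2-formyl-3,5-dimethoxy-1,4-phenylene bis(2,2-dimethylpropanoate) | CC(C)(C)C(=O)Oc1cc(OC)c(OC(=O)C(C)(C)C)c(OC)c1C=O | intermediate
6 | 3,6-bis[(2,2-dimethylpropanoyl)oxy]-2,4-dimethoxybenzoic acid | CC(C)(C)C(=O)Oc1cc(OC)c(OC(=O)C(C)(C)C)c(OC)c1C(=O)O | intermediate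
7 | 3,4,5-trihydroxybenzaldehyde | O=Cc1cc(O)c(O)c(O)c1 | starting material
8 | 3,4,5-tris(benzyloxy)benzaldehyde | O=Cc1cc(OCc2ccccc2)c(OCc2ccccc2)c(OCc2ccccc2)c1 | intermediate
9 | 1,2,3-tris(benzyloxy)-5-ethynylbenzene | C#Cc1cc(OCc2ccccc2)c(OCc2ccccc2)c(OCc2ccccc2)c1 | intermediate
10 | 3,6-bis[(2,2-dimethylpropanoyl)oxy]-2,4-dimethoxybenzoyl chloride (not isolated) | CC(C)(C)C(=O)Oc1cc(OC)c(OC(=O)C(C)(C)C)c(OC)c1C(=O)Cl | intermediate
11 | 3,5-dimethoxy-2-{3-[3,4,5-tris(benzyloxy)phenyl]prop-2-ynoyl}-1,4-phenylene bis(2,2-dimethylpropanoate) | CC(C)(C)C(=O)Oc1cc(OC)c(OC(=O)C(C)(C)C)c(OC)c1C(=O)C#Cc1cc(OCc2ccccc2)c(OCc2ccccc2)c(OCc2ccccc2)c1 | intermediate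
12 | 3-iodo-7-methoxy-4-oxo-2-[3,4,5-tris(benzyloxy)phenyl]-4H-chromene-5,8-diyl bis(2,2-dimethylpropanoate) | COc1cc(OC(=O)C(C)(C)C)c2c(=O)c(I)c(-c3cc(OCc4ccccc4)c(OCc4ccccc4)c(OCc4ccccc4)c3)oc2c1OC(=O)C(C)(C)C | intermediate
13 | 5,8-dihydroxy-3-iodo-7-methoxy-2-[3,4,5-tris(benzyloxy)phenyl]-4H-chromen-4-one (in the flask as its disodium salt; not isolated) | COc1cc(O)c2c(=O)c(I)c(-c3cc(OCc4ccccc4)c(OCc4ccccc4)c(OCc4ccccc4)c3)oc2c1O | intermediate
14 | 5,8-dihydroxy-3,7-dimethoxy-2-[3,4,5-tris(benzyloxy)phenyl]-4H-chromen-4-one | COc1cc(O)c2c(=O)c(OC)c(-c3cc(OCc4ccccc4)c(OCc4ccccc4)c(OCc4ccccc4)c3)oc2c1O | intermediate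
15 | 5,8-dihydroxy-3,7-dimethoxy-2-(3,4,5-trihydroxyphenyl)-4H-chromen-4-one | COc1cc(O)c2c(=O)c(OC)c(-c3cc(O)c(O)c(O)c3)oc2c1O | target

## Step count and least certain steps

Total step count: 9. Longest linear sequence: 7 steps (steps 1, 2, 3, 6, 7, 8, 9, from 1 to 15); the ring B branch (steps 4 and 5) joins at step 6.

**Step 7 (key step).** The most likely failure is that the C8a methoxyl attacks too slowly. It is crowded between the C8 pivalate and an aroyl group twisted out of the ring plane by two ortho substituents, so addition of iodine and chlorine across the triple bond, or iodination of ring B, may outrun the closure.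

The fallback sets out from 5 and returns at 12. It closes ring C through a free phenol and introduces iodine afterwards. BCl3 in CH2Cl2 at −78 → 0 °C should cleave only the methyl ether chelated to the formyl group (no benzyl ether is present yet), giving 2-formyl-3-hydroxy-5-methoxy-1,4-phenylene bis(2,2-dimethylpropanoate) F1. Acetylation (Ac2O, pyridine) would give 3-(acetyloxy)-2-formyl-5-methoxy-1,4-phenylene bis(2,2-dimethylpropanoate) F2, and chlorite oxidation as in step 3 would give 2-(acetyloxy)-3,6-bis[(2,2-dimethylpropanoyl)oxy]-4-methoxybenzoic acid F3. Oxalyl chloride would convert this into 2-(acetyloxy)-3,6-bis[(2,2-dimethylpropanoyl)oxy]-4-methoxybenzoyl chloride F4, used crude, and coupling with 9 as in step 6 would give 3-(acetyloxy)-5-methoxy-2-{3-[3,4,5-tris(benzyloxy)phenyl]prop-2-ynoyl}-1,4-phenylene bis(2,2-dimethylpropanoate) F5. Et2NH in DMF at rt should remove the unhindered acetate in preference to the pivalates and close ring C by 6-endo conjugate addition of the freed C8a phenoxide, relayed through the amine adduct of the ynone; the product would be 7-methoxy-4-oxo-2-[3,4,5-tris(benzyloxy)phenyl]-4H-chromene-5,8-diyl bis(2,2-dimethylpropanoate) F6. Iodination at C3, the α-carbon of the vinylogous ester, with I2 and (NH4)2Ce(NO3)6 in MeCN should then return to 12.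

**Step 8.** The most likely failures are reductive loss of iodine, opening of ring C by methoxide at C2 followed by intramolecular displacement of iodide (ring contraction), and air oxidation of the hydroquinone bis-phenoxide at 110 °C.

The fallback sets out from 12 and returns at 14. It makes the C3–O bond through boron instead of copper, with the esters still in place. Iodine–magnesium exchange with iPrMgCl·LiCl in THF at −78 → −40 °C, a temperature at which aryl pivalates tolerate the reagent, should give chloro{7-methoxy-4-oxo-5,8-bis[(2,2-dimethylpropanoyl)oxy]-2-[3,4,5-tris(benzyloxy)phenyl]-4H-chromen-3-yl}magnesium F7. Trapping with B(OMe)3 would give dimethyl {7-methoxy-4-oxo-5,8-bis[(2,2-dimethylpropanoyl)oxy]-2-[3,4,5-tris(benzyloxy)phenyl]-4H-chromen-3-yl}boronate F8, and oxidation in the same flask with NaBO3·4H2O would give 3-hydroxy-7-methoxy-4-oxo-2-[3,4,5-tris(benzyloxy)phenyl]-4H-chromene-5,8-diyl bis(2,2-dimethylpropanoate) F9. O-Methylation (MeI, K2CO3, acetone) would give 3,7-dimethoxy-4-oxo-2-[3,4,5-tris(benzyloxy)phenyl]-4H-chromene-5,8-diyl bis(2,2-dimethylpropanoate) F10, and methanolysis of the pivalates (NaOMe, MeOH, rt, argon) returns to 14.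

**Step 6.** The most likely failure is slow oxidative addition of the di-ortho-substituted aroyl chloride, which leaves time for copper-mediated homocoupling of the alkyne (Glaser) or for decarbonylation of the acylpalladium intermediate.

The fallback sets out from 5 and returns at 11. It forms the C4–C3 bond by carbonyl addition. The lithium acetylide of 9 (n-BuLi, THF, −78 °C) is added to 5 and the mixture is quenched at −78 °C with AcOH, so that the alkoxide is protonated before it can take over the neighbouring pivaloyl group. This should give racemic 2-{1-hydroxy-3-[3,4,5-tris(benzyloxy)phenyl]prop-2-yn-1-yl}-3,5-dimethoxy-1,4-phenylene bis(2,2-dimethylpropanoate) F11. Oxidation of the propargylic alcohol with MnO2 in CH2Cl2 gives 11.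

**Step 2.** The most likely failures are loss of the methyl group ortho to the new formyl group through chelation to titanium, and sluggish substitution at a position flanked by a methoxyl and an acyloxy group.

The fallback sets out from 4 and returns at 11, bypassing 5, 6 and 10. Iodination with N-iodosuccinimide and CF3CO2H (cat.) in MeCN should give 2-iodo-3,5-dimethoxy-1,4-phenylene bis(2,2-dimethylpropanoate) F12. Carbonylative Sonogashira coupling of F12 with 9 (PdCl2(PPh3)2, CO at 1 atm, Et3N, THF, 50 °C) would install the carbonyl carbon and the alkyne in one operation.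

## Further compounds

F1 | step 7 | 2-formyl-3-hydroxy-5-methoxy-1,4-phenylene bis(2,2-dimethylpropanoate) | CC(C)(C)C(=O)Oc1cc(OC)c(OC(=O)C(C)(C)C)c(O)c1C=O
F2 | step 7 | 3-(acetyloxy)-2-formyl-5-methoxy-1,4-phenylene bis(2,2-dimethylpropanoate) | CC(=O)Oc1c(C=O)c(OC(=O)C(C)(C)C)cc(OC)c1OC(=O)C(C)(C)C
F3 | step 7 | 2-(acetyloxy)-3,6-bis[(2,2-dimethylpropanoyl)oxy]-4-methoxybenzoic acid | CC(=O)Oc1c(C(=O)O)c(OC(=O)C(C)(C)C)cc(OC)c1OC(=O)C(C)(C)C
F4 | step 7 | 2-(acetyloxy)-3,6-bis[(2,2-dimethylpropanoyl)oxy]-4-methoxybenzoyl chloride | CC(=O)Oc1c(C(=O)Cl)c(OC(=O)C(C)(C)C)cc(OC)c1OC(=O)C(C)(C)C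
F5 | step 7 | 3-(acetyloxy)-5-methoxy-2-{3-[3,4,5-tris(benzyloxy)phenyl]prop-2-ynoyl}-1,4-phenylene bis(2,2-dimethylpropanoate) | CC(=O)Oc1c(C(=O)C#Cc2cc(OCc3ccccc3)c(OCc3ccccc3)c(OCc3ccccc3)c2)c(OC(=O)C(C)(C)C)cc(OC)c1OC(=O)C(C)(C)C
F6 | step 7 | 7-methoxy-4-oxo-2-[3,4,5-tris(benzyloxy)phenyl]-4H-chromene-5,8-diyl bis(2,2-dimethylpropanoate) | COc1cc(OC(=O)C(C)(C)C)c2c(=O)cc(-c3cc(OCc4ccccc4)c(OCc4ccccc4)c(OCc4ccccc4)c3)oc2c1OC(=O)C(C)(C)C
F7 | step 8 | chloro{7-methoxy-4-oxo-5,8-bis[(2,2-dimethylpropanoyl)oxy]-2-[3,4,5-tris(benzyloxy)phenyl]-4H-chromen-3-yl}magnesium | COc1cc(OC(=O)C(C)(C)C)c2c(=O)c([Mg]Cl)c(-c3cc(OCc4ccccc4)c(OCc4ccccc4)c(OCc4ccccc4)c3)oc2c1OC(=O)C(C)(C)C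
F8 | step 8 | dimethyl {7-methoxy-4-oxo-5,8-bis[(2,2-dimethylpropanoyl)oxy]-2-[3,4,5-tris(benzyloxy)phenyl]-4H-chromen-3-yl}boronate | COc1cc(OC(=O)C(C)(C)C)c2c(=O)c(B(OC)OC)c(-c3cc(OCc4ccccc4)c(OCc4ccccc4)c(OCc4ccccc4)c3)oc2c1OC(=O)C(C)(C)C
F9 | step 8 | 3-hydroxy-7-methoxy-4-oxo-2-[3,4,5-tris(benzyloxy)phenyl]-4H-chromene-5,8-diyl bis(2,2-dimethylpropanoate) | COc1cc(OC(=O)C(C)(C)C)c2c(=O)c(O)c(-c3cc(OCc4ccccc4)c(OCc4ccccc4)c(OCc4ccccc4)c3)oc2c1OC(=O)C(C)(C)C
F10 | step 8 | 3,7-dimethoxy-4-oxo-2-[3,4,5-tris(benzyloxy)phenyl]-4H-chromene-5,8-diyl bis(2,2-dimethylpropanoate) | COc1cc(OC(=O)C(C)(C)C)c2c(=O)c(OC)c(-c3cc(OCc4ccccc4)c(OCc4ccccc4)c(OCc4ccccc4)c3)oc2c1OC(=O)C(C)(C)C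
F11 | step 6 | 2-{1-hydroxy-3-[3,4,5-tris(benzyloxy)phenyl]prop-2-yn-1-yl}-3,5-dimethoxy-1,4-phenylene bis(2,2-dimethylpropanoate) (racemic) | CC(C)(C)C(=O)Oc1cc(OC)c(OC(=O)C(C)(C)C)c(OC)c1C(O)C#Cc1cc(OCc2ccccc2)c(OCc2ccccc2)c(OCc2ccccc2)c1
F12 | step 2 | 2-iodo-3,5-dimethoxy-1,4-phenylene bis(2,2-dimethylpropanoate) | COc1cc(OC(=O)C(C)(C)C)c(I)c(OC)c1OC(=O)C(C)(C)C
A1 | alternative 1 | 3,6-bis(benzyloxy)-4-methoxy-2-{2-oxo-1-[3,4,5-tris(benzyloxy)phenyl]ethoxy}benzaldehyde (racemic) | COc1cc(OCc2ccccc2)c(C=O)c(OC(C=O)c2cc(OCc3ccccc3)c(OCc3ccccc3)c(OCc3ccccc3)c2)c1OCc1ccccc1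
A2 | alternative 1 | 5,8-bis(benzyloxy)-3-hydroxy-7-methoxy-2-[3,4,5-tris(benzyloxy)phenyl]chroman-4-one (racemic mixture of diastereomers) | COc1cc(OCc2ccccc2)c2c(c1OCc1ccccc1)OC(c1cc(OCc3ccccc3)c(OCc3ccccc3)c(OCc3ccccc3)c1)C(O)C2=O
A3 | alternative 2 | 2,5-bis(benzyloxy)-6-iodo-3-methoxyphenol | COc1cc(OCc2ccccc2)c(I)c(O)c1OCc1ccccc1
A4 | alternative 2 | 5,8-bis(benzyloxy)-7-methoxy-2-[3,4,5-tris(benzyloxy)phenyl]-4H-chromen-4-one | COc1cc(OCc2ccccc2)c2c(=O)cc(-c3cc(OCc4ccccc4)c(OCc4ccccc4)c(OCc4ccccc4)c3)oc2c1OCc1ccccc1
A5 | alternative 3 | 2-methoxy-5-{2-methoxy-3-oxo-3-[3,4,5-tris(benzyloxy)phenyl]propanoyl}cyclohexa-2,5-diene-1,4-dione (racemic at the methine) | COC1=CC(=O)C(C(=O)C(OC)C(=O)c2cc(OCc3ccccc3)c(OCc3ccccc3)c(OCc3ccccc3)c2)=CC1=O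
A6 | alternative 3 | 5,8-dihydroxy-3,7-dimethoxy-2-[3,4,5-tris(benzyloxy)phenyl]-4H-chromen-4-one | COc1cc(O)c2c(=O)c(OC)c(-c3cc(OCc4ccccc4)c(OCc4ccccc4)c(OCc4ccccc4)c3)oc2c1O
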